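**Strategy.** The oxan-4-one ring has its C4 carbonyl between two methylenes, C3 and C5, each leading to a carbon bonded to the ring oxygen O1 (benzylic C2 and C6). The route reads this 1,3-relationship on both sides of C4 as an acyl dianion joined to two terminal epoxides. In one flask a lithiated 2-silyl-1,3-dithiane opens the vanillin-derived aryl oxirane (C3–C4), silicon then migrates from carbon to oxygen, and the regenerated carbanion opens an erythro epoxy benzyl ether that already carries C6 and C1′ (C4–C5). The precursor set is thus the silyl dithiane and two CH2-terminated epoxides; the open-chain product holds the whole C2–C2′ chain, and acid later closes O1–C2 to the cis ring.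

Key step: step 6

Remark on the chemistry: the target is (2S,6R)-2-(4-hydroxy-3-methoxyphenyl)-6-[(1S)-1-hydroxy-2-(4-hydroxyphenyl)ethyl]oxan-4-one, with cis substituents at C2 and C6 (locants O1, C2 aryl, C3, C4 carbonyl, C5, C6, side chain C1′ and C2′). Aryl oxirane 2 is used as the racemate, because an ylide epoxidation gives no enantiocontrol and its carbinol carbon (later C2) is ionised and reset under thermodynamic control in step 7. Compounds 12, 13 and 14 are therefore carried as both epimers at that carbon and converge on 15.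

Step 1
Reactants: 1 O-benzylvanillin [4-(benzyloxy)-3-methoxybenzaldehyde]
Product: 2 rac-2-[4-(benzyloxy)-3-methoxyphenyl]oxirane
Conditions: Me3S+ I−, KOtBu, DMSO/THF, 0 °C → rt; filtration through basic Al2O3, used at once
Reagents that add atoms: trimethylsulfonium iodide, C[S+](C)C.[I-]
Why: Corey–Chaykovsky epoxidation, in which dimethylsulfonium methylide adds to the aldehyde and the betaine closes to the terminal epoxide; no stereocontrol is required, and the acid-labile electron-rich oxirane is kept away from silica and stored cold.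

Step 2
Reactants: 3 4-(benzyloxy)phenylmagnesium bromide (4-BnOC6H4MgBr, THF solution); 4 (S)-epichlorohydrin
Product: 5 (2S)-1-[4-(benzyloxy)phenyl]-3-chloropropan-2-ol
Conditions: CuI (10 mol %), THF, −40 → 0 °C
Reagents that add atoms: none
Why: Copper-catalysed Grignard opening of the epoxide at its unsubstituted carbon (SN2) leaves the oxygen-bearing stereocenter untouched, so the (S) configuration of the later C1′ is taken from the chiral pool.

Step 3
Reactants: 5 (2S)-1-[4-(benzyloxy)phenyl]-3-chloropropan-2-ol
Product: 7 (2S)-1-[4-(benzyloxy)phenyl]but-3-en-2-ol, via (2S)-2-[4-(benzyloxy)benzyl]oxirane 6 (not isolated)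
Conditions: Me3S+ I− (4 equiv), n-BuLi (3.8 equiv), THF, −10 °C → rt
Reagents that add atoms: trimethylsulfonium iodide, C[S+](C)C.[I-]
Why: Sulfonium-ylide one-carbon homologation of a terminal epoxide to an allylic alcohol, in which excess dimethylsulfonium methylide first closes the chlorohydrin to 6, then opens it at CH2 and eliminates Me2S from the betaine, none of which touches the carbinol stereocenter.

Step 4
Reactants: 7 (2S)-1-[4-(benzyloxy)phenyl]but-3-en-2-ol
Product: 8 (1S)-2-[4-(benzyloxy)phenyl]-1-[(2R)-oxiran-2-yl]ethan-1-ol (erythro epoxy alcohol)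
Conditions: Ti(OiPr)4 (1.0 equiv), L-(+)-DIPT (1.2 equiv), t-BuOOH (2 equiv), 4 Å MS, CH2Cl2, −20 °C; citric acid work-up
Reagents that add atoms: tert-butyl hydroperoxide, CC(C)(C)OO
Why: Katsuki–Sharpless asymmetric epoxidation in its matched sense, since for L-(+)-tartrate the (S)-carbinol is the fast-reacting enantiomer of this alcohol class and oxygen is delivered to the face that gives the erythro product, so the new epoxide carbon (later C6) is set as R by reagent and substrate acting together.

Step 5
Reactants: 8 (1S)-2-[4-(benzyloxy)phenyl]-1-[(2R)-oxiran-2-yl]ethan-1-ol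
Product: 9 (2R)-2-{(1S)-1-(benzyloxy)-2-[4-(benzyloxy)phenyl]ethyl}oxirane
Conditions: NaH, BnBr, n-Bu4NI (cat.), THF, 0 °C → rt
Reagents that add atoms: benzyl bromide, BrCc1ccccc1
Why: Williamson O-benzylation of the sodium alkoxide, which in aprotic THF under iodide catalysis should outrun Payne migration of the adjacent epoxide and touches no stereocenter.

Step 6
Reactants: 10 2-(tert-butyldimethylsilyl)-1,3-dithiane; 2 rac-2-[4-(benzyloxy)-3-methoxyphenyl]oxirane; 9 (2R)-2-{(1S)-1-(benzyloxy)-2-[4-(benzyloxy)phenyl]ethyl}oxirane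
Product: 14 (2R,3S)-3-(benzyloxy)-4-[4-(benzyloxy)phenyl]-1-(2-{2-[4-(benzyloxy)-3-methoxyphenyl]-2-[(tert-butyldimethylsilyl)oxy]ethyl}-1,3-dithian-2-yl)butan-2-ol (both epimers at the silyloxy carbon), via 2-lithio-2-(tert-butyldimethylsilyl)-1,3-dithiane 11 (not isolated), via lithium alkoxide of the first epoxide adduct 12 (not isolated), via O-silylated 2-lithio-1,3-dithiane 13 (not isolated)
Conditions: t-BuLi, Et2O, −78 → −45 °C; 2 (1.0 equiv), Et2O, −78 → −25 °C; then 9 (0.9 equiv), THF/HMPA, −78 → 0 °C
Reagents that add atoms: none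
Why: t-BuLi deprotonates 10 to 11, which opens 2 by SN2 at the unsubstituted epoxide carbon (C3–C4) to give alkoxide 12; in Et2O this alkoxide keeps its C-silyl group, and only when HMPA is added does a 1,4-Brook rearrangement move silicon to the benzylic oxygen and regenerate a dithiane carbanion 13, which opens 9 at its CH2 (C4–C5). The closest known reaction type is the one-flask three-component linchpin coupling of a 2-silyl-1,3-dithiane with two different terminal epoxides (type 1 anion relay chemistry). No ring is closed. No stereocenter is created, because both epoxides react at CH2: C6 and C1′ of 9 are carried over unchanged and the silyloxy carbon keeps the racemic configuration of 2. The step needs terminal regioselectivity at both epoxides and a strict order of events; the bulky silyl dithiane anion under strongly basic conditions favours CH2 over the benzylic carbon of 2, and the solvent gate on the Brook shift ensures that the labile aryl oxirane is consumed before the valuable epoxide 9 meets a carbanion.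

Step 7
Reactants: 14 open-chain silyl ether dithiane (both epimers)
Product: 15 (8S,10R)-8-[4-(benzyloxy)-3-methoxyphenyl]-10-{(1S)-1-(benzyloxy)-2-[4-(benzyloxy)phenyl]ethyl}-9-oxa-1,5-dithiaspiro[5.5]undecane (the 2,6-cis oxane, C4 masked as the dithiane)
Conditions: TsOH·H2O (0.3 equiv), CH2Cl2, 0 °C → rt
Reagents that add atoms: none
Why: Acid-promoted SN1 cycloetherification, in which the benzylic silyl ether ionises to a 4-alkoxy-3-methoxybenzyl cation that the C6 hydroxyl captures through a chair transition state; because this electron-rich 2-aryl oxane re-ionises under the same acid, both epimers of 14 should converge on the diequatorial cis ring, setting C2 as S while C6, C1′, the dithiane and the benzyl ethers are untouched.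

Step 8
Reactants: 15 cis spiro-dithiane oxane
Product: 16 (2S,6R)-2-[4-(benzyloxy)-3-methoxyphenyl]-6-{(1S)-1-(benzyloxy)-2-[4-(benzyloxy)phenyl]ethyl}oxan-4-one
Conditions: MeI, CaCO3, MeCN/H2O (9:1), 45 °C
Reagents that add atoms: water, O
Why: Alkylative dithioacetal hydrolysis, in which S-methylation makes sulfur a leaving group and water unmasks the C4 ketone; the method is non-oxidative, so the electron-rich arenes and benzyl ethers survive, and CaCO3 buffers the HI so that the β-alkoxy ketone is not opened.

Step 9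
Reactants: 16 tribenzyl oxan-4-one
Product: 17 (2S,6R)-2-(4-hydroxy-3-methoxyphenyl)-6-[(1S)-1-hydroxy-2-(4-hydroxyphenyl)ethyl]oxan-4-one (target)
Conditions: H2 (1 atm), 10% Pd/C, EtOAc, rt
Reagents that add atoms: none
Why: Heterogeneous catalytic hydrogenolysis should remove the two aryl benzyl ethers quickly and the secondary alkyl benzyl ether more slowly, while the ketone is inert at 1 atm in EtOAc and the hindered endocyclic C2–O1 benzylic bond is cleaved much more slowly, so the reaction is stopped at complete debenzylation.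

**Compound list**

1 | O-benzylvanillin, 4-(benzyloxy)-3-methoxybenzaldehyde | COc1cc(C=O)ccc1OCc1ccccc1 | starting material
2 | rac-2-[4-(benzyloxy)-3-methoxyphenyl]oxirane | COc1cc(C2CO2)ccc1OCc1ccccc1 | intermediate
3 | 4-(benzyloxy)phenylmagnesium bromide (THF solution) | Br[Mg]c1ccc(OCc2ccccc2)cc1 | starting material
4 | (S)-epichlorohydrin, (2S)-2-(chloromethyl)oxirane | ClC[C@@H]1CO1 | starting material
5 | (2S)-1-[4-(benzyloxy)phenyl]-3-chloropropan-2-ol | ClC[C@@H](O)Cc1ccc(OCc2ccccc2)cc1 | intermediate
6 | (2S)-2-[4-(benzyloxy)benzyl]oxirane (not isolated) | C1[C@@H](O1)Cc2ccc(OCc3ccccc3)cc2 | intermediate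
7 | (2S)-1-[4-(benzyloxy)phenyl]but-3-en-2-ol | C=C[C@@H](O)Cc1ccc(OCc2ccccc2)cc1 | intermediate
8 | (1S)-2-[4-(benzyloxy)phenyl]-1-[(2R)-oxiran-2-yl]ethan-1-ol | C1[C@H]([C@@H](O)Cc2ccc(OCc3ccccc3)cc2)O1 | intermediate
9 | (2R)-2-{(1S)-1-(benzyloxy)-2-[4-(benzyloxy)phenyl]ethyl}oxirane | C1[C@H]([C@@H](OCc2ccccc2)Cc2ccc(OCc3ccccc3)cc2)O1 | intermediate
10 | 2-(tert-butyldimethylsilyl)-1,3-dithiane | CC(C)(C)[Si](C)(C)C1SCCCS1 | starting material
11 | 2-lithio-2-(tert-butyldimethylsilyl)-1,3-dithiane (not isolated) | [Li]C1([Si](C)(C)C(C)(C)C)SCCCS1 | intermediate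
12 | lithium 1-[4-(benzyloxy)-3-methoxyphenyl]-2-[2-(tert-butyldimethylsilyl)-1,3-dithian-2-yl]ethan-1-olate, racemic (not isolated) | COc1cc(C(O[Li])CC2([Si](C)(C)C(C)(C)C)SCCCS2)ccc1OCc1ccccc1 | intermediate
13 | 2-lithio-2-{2-[4-(benzyloxy)-3-methoxyphenyl]-2-[(tert-butyldimethylsilyl)oxy]ethyl}-1,3-dithiane, racemic (not isolated) | COc1cc(C(O[Si](C)(C)C(C)(C)C)CC2([Li])SCCCS2)ccc1OCc1ccccc1 | intermediate
14 | (2R,3S)-3-(benzyloxy)-4-[4-(benzyloxy)phenyl]-1-(2-{2-[4-(benzyloxy)-3-methoxyphenyl]-2-[(tert-butyldimethylsilyl)oxy]ethyl}-1,3-dithian-2-yl)butan-2-ol, both epimers at the silyloxy carbon | COc1cc(C(O[Si](C)(C)C(C)(C)C)CC2(SCCCS2)C[C@@H](O)[C@@H](OCc3ccccc3)Cc3ccc(OCc4ccccc4)cc3)ccc1OCc1ccccc1 | intermediate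
15 | (8S,10R)-8-[4-(benzyloxy)-3-methoxyphenyl]-10-{(1S)-1-(benzyloxy)-2-[4-(benzyloxy)phenyl]ethyl}-9-oxa-1,5-dithiaspiro[5.5]undecane | COc1cc([C@@H]2CC3(SCCCS3)C[C@H]([C@@H](OCc4ccccc4)Cc4ccc(OCc5ccccc5)cc4)O2)ccc1OCc1ccccc1 | intermediate
16 | (2S,6R)-2-[4-(benzyloxy)-3-methoxyphenyl]-6-{(1S)-1-(benzyloxy)-2-[4-(benzyloxy)phenyl]ethyl}oxan-4-one | COc1cc([C@@H]2CC(=O)C[C@H]([C@@H](OCc3ccccc3)Cc3ccc(OCc4ccccc4)cc3)O2)ccc1OCc1ccccc1 | intermediate
17 | (2S,6R)-2-(4-hydroxy-3-methoxyphenyl)-6-[(1S)-1-hydroxy-2-(4-hydroxyphenyl)ethyl]oxan-4-one | COc1cc([C@@H]2CC(=O)C[C@H]([C@@H](O)Cc3ccc(O)cc3)O2)ccc1O | target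

**Count.** Total steps: 9. Longest linear sequence: 8 steps (steps 2 to 9, from 3 and 4).

**Steps most likely to fail**

Step 6. The silyl migration may start too early or stay incomplete, so that one epoxide adds twice or the sequence stalls at the mono-adduct. The electron-rich aryl oxirane may also open at the benzylic carbon or rearrange under lithium ion catalysis. Fallback: the coupling would be run as two separate Corey–Seebach alkylations. It sets out from 2 and commercial 1,3-dithiane. Lithiation of the dithiane (n-BuLi, THF, −30 °C) and opening of 2 should give rac-1-[4-(benzyloxy)-3-methoxyphenyl]-2-(1,3-dithian-2-yl)ethan-1-ol F1. Silylation (TBSCl, imidazole, DMF) should give its tert-butyldimethylsilyl ether F2. Deprotonation of F2 (t-BuLi, THF/HMPA, −78 °C) generates carbanion 13 directly, and addition of 9 should return the route at 14.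

Step 7. The benzylic cation may lose a proton to give the styrene, be captured intermolecularly, or fail to equilibrate fully to the cis ring. Fallback: the ring would be closed by conjugate addition instead of cation capture. It sets out from 14. Dithiane hydrolysis (MeI, CaCO3, aqueous MeCN) should give the ketone (5R,6S)-6-(benzyloxy)-1-[4-(benzyloxy)-3-methoxyphenyl]-7-[4-(benzyloxy)phenyl]-1-[(tert-butyldimethylsilyl)oxy]-5-hydroxyheptan-3-one F3. TsOH·H2O in CH2Cl2 should then eliminate the silanol on the benzylic side to the enone (1E,5R,6S)-6-(benzyloxy)-1-[4-(benzyloxy)-3-methoxyphenyl]-7-[4-(benzyloxy)phenyl]-5-hydroxyhept-1-en-3-one F4, which is not isolated. Reversible 6-endo oxa-Michael addition of the C6 hydroxyl should give the thermodynamic cis ring, and the route is rejoined at 16, with step 8 omitted.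

Step 9. Hydrogenolysis may also cleave the benzylic C2–O1 ring bond, the secondary benzyl ether may react sluggishly, and traces of sulfur from step 8 may poison the catalyst. Fallback: the benzyl ethers would be removed by Lewis-acid dealkylation instead of hydrogenolysis. It sets out from 16 and uses BCl3 with pentamethylbenzene as cation scavenger in CH2Cl2 at −78 °C, which should give 17 directly; no new compound is made (F0).

**Further compounds**

F1 | step 6 | rac-1-[4-(benzyloxy)-3-methoxyphenyl]-2-(1,3-dithian-2-yl)ethan-1-ol | COc1cc(C(O)CC2SCCCS2)ccc1OCc1ccccc1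
F2 | step 6 | rac-{1-[4-(benzyloxy)-3-methoxyphenyl]-2-(1,3-dithian-2-yl)ethoxy}(tert-butyl)dimethylsilane | COc1cc(C(O[Si](C)(C)C(C)(C)C)CC2SCCCS2)ccc1OCc1ccccc1
F3 | step 7 | (5R,6S)-6-(benzyloxy)-1-[4-(benzyloxy)-3-methoxyphenyl]-7-[4-(benzyloxy)phenyl]-1-[(tert-butyldimethylsilyl)oxy]-5-hydroxyheptan-3-one, both C1 epimers | COc1cc(C(O[Si](C)(C)C(C)(C)C)CC(=O)C[C@@H](O)[C@@H](OCc2ccccc2)Cc2ccc(OCc3ccccc3)cc2)ccc1OCc1ccccc1
F4 | step 7 | (1E,5R,6S)-6-(benzyloxy)-1-[4-(benzyloxy)-3-methoxyphenyl]-7-[4-(benzyloxy)phenyl]-5-hydroxyhept-1-en-3-one | COc1cc(/C=C/C(=O)C[C@@H](O)[C@@H](OCc2ccccc2)Cc2ccc(OCc3ccccc3)cc2)ccc1OCc1ccccc1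
F0 | step 9 | none | none
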